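**Retrosynthetic overview**
1. Both tetramethylcyclohexanetrione (syncarpic) rings are cut at once. Each splits into the CH2–C(=O)–OAr unit of a dihydrocoumarin (2 ring carbons) and ring-opened 2,2,4,4-tetramethylcyclobutane-1,3-dione (4 ring carbons). The leaving groups are the target's own phenols, so no atom is lost.
2. The tricyclic bis(dihydrocoumarin) is cut at its two aryl–CH bonds and two lactone C–O bonds. This gives two successive carbene-catalysed [3+3] annulations of hexanoylphloroglucinol, first with (E)-4-methylpent-2-enal and then with (E)-5-methylhex-2-enal. Each annulation sets one benzylic stereocentre under catalyst control.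
3. Hexanoylphloroglucinol comes from phloroglucinol and hexanoyl chloride.
4. Ring order: arene (bought) → lactone ring A (isopropyl centre) → lactone ring B (isobutyl centre) → carbocyclic rings C and D together in one operation, with rings A and B opening as C and D close.

Reading of the target: both benzylic carbons are (R), with priorities enol-trione C > aryl C > alkyl > H. The two centres have the same spatial sense, so one catalyst antipode serves both annulations.

Assumption: the (5aR,10bS) antipode of the aminoindanol-derived N-mesityl triazolium salt is taken to leave the Si face of C-β of its bound enoyl group open; if step 2 gives the enantiomer of 6, the equally available (5aS,10bR) antipode is used in steps 2 and 3 and nothing else changes.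

**Step 1**
Reactants: 1 phloroglucinol; 2 hexanoyl chloride
Product: 3 1-(2,4,6-trihydroxyphenyl)hexan-1-one
Conditions: AlCl3 (3.5 equiv), CH2Cl2–MeNO2, 0 → 40 °C; then ice, 1 M HCl
Reagents that add atoms: hexanoyl chloride (2), CCCCCC(=O)Cl
Why: Friedel–Crafts acylation of the very electron-rich triol stops after one acyl group because the chelated aryl ketone–AlCl3 complex is deactivated; no stereocentre is formed.

**Step 2**
Reactants: 3 1-(2,4,6-trihydroxyphenyl)hexan-1-one; 4 (E)-4-methylpent-2-enal
Product: 6 (4R)-6-hexanoyl-5,7-dihydroxy-4-isopropylchroman-2-one, via 4-methylpent-2-enoyl azolium cation 5 (not isolated)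
Conditions: (5aR,10bS)-2-mesityl-5a,10b-dihydro-4H,6H-indeno[2,1-b][1,2,4]triazolo[4,3-d][1,4]oxazin-2-ium chloride (10 mol%), iPr2NEt (0.5 equiv), 3,3',5,5'-tetra-tert-butyl-4,4'-diphenoquinone (1.1 equiv), 4 Å MS, THF–toluene 1:1, 4 (1.05 equiv) added over 4 h, 23 °C
Reagents that add atoms: (E)-4-methylpent-2-enal (4), CC(C)/C=C/C=O
Why: This is an oxidative N-heterocyclic-carbene [3+3] annulation of a stable enol (Coates–Claisen / Michael–lactonisation type), in which the acylphloroglucinolate, a vinylogous 1,3-dicarbonyl nucleophile as acidic as the enols known to work, bonds through its free ring carbon to the Si face of C-β of 5 (the face away from the indane wall) and so sets the (R) centre, the para-phenol oxygen closes the lactone and releases the carbene, and the lactone deactivates the ring so that annulation stops at one.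

**Step 3**
Reactants: 6 (4R)-6-hexanoyl-5,7-dihydroxy-4-isopropylchroman-2-one; 7 (E)-5-methylhex-2-enal
Product: 9 (4R,10S)-6-hexanoyl-5-hydroxy-10-isobutyl-4-isopropyl-3,4,9,10-tetrahydro-2H,8H-pyrano[2,3-f]chromene-2,8-dione, via 5-methylhex-2-enoyl azolium cation 8 (not isolated)
Conditions: (5aR,10bS)-2-mesityl-5a,10b-dihydro-4H,6H-indeno[2,1-b][1,2,4]triazolo[4,3-d][1,4]oxazin-2-ium chloride (20 mol%), iPr2NEt (1.0 equiv), 3,3',5,5'-tetra-tert-butyl-4,4'-diphenoquinone (1.2 equiv), 4 Å MS, THF–toluene 1:1, 40 °C
Reagents that add atoms: (E)-5-methylhex-2-enal (7), CC(C)C/C=C/C=O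
Why: The same oxidative carbene [3+3] annulation acts on the only free ring carbon (C-8) and its only free neighbouring phenol (7-OH), the same catalyst again opens the Si face of C-β of 8 so the new centre has the same spatial sense as the first (labelled S only because CH2C=O now outranks isobutyl), and the minor enantiomer of 6 is turned mainly into a separable diastereomer (Horeau-type enrichment).

**Step 4**
Reactants: 9 (4R,10S)-bis-lactone; 10 2,2,4,4-tetramethylcyclobutane-1,3-dione (2 equiv incorporated)
Product: 12 target, via bis(3-oxoacyl) dilactone polyenolate 11 (not isolated)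
Conditions: 9 + 10 (2.2 equiv), THF, −78 °C; LiN(SiMe3)2 (6.0 equiv) dropwise; −78 → 23 °C, 6 h; cold 1 M HCl
Reagents that add atoms: 2,2,4,4-tetramethylcyclobutane-1,3-dione (10), CC1(C)C(=O)C(C)(C)C1=O
Why: Proposed new method: each lithium lactone enolate adds to a strained, non-enolisable C=O of 10, the cyclobutanolate fragments by retro-Claisen ring opening (strain release) to the 3-acyl lactone 11 carrying a Me2C enolate (re-formed by the excess base if the acidic C-3 H quenches it), and that carbon attacks the aryl-ester carbonyl in a six-membered Dieckmann closure that expels the ring phenoxide, so two carbocycles form while two lactones open and any O-acylated enol lactone is returned by phenoxide to the only sink, the stabilised triketone enolate; the closest known reaction types are the alkoxide-induced ring opening of 10 to 2,2,4-trimethyl-3-oxopentanoates, the ester-enolate chain by which base converts dimethylketene dimer into hexamethylcyclohexane-1,3,5-trione, and the Dieckmann synthesis of syncarpic acid from methyl 2,2,4,4-tetramethyl-3,5-dioxohexanoate; no stereocentre is made, the two benzylic centres lie β to the enolates, carry no acidic H and cannot leave by retro-Michael from the fully deprotonated aprotic polyanion, and the former lactone α-carbons end as planar enol carbons, which gives the (R,R) target (the isobutyl centre changes label from S to R by priority only).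

**Compound list**
1 | phloroglucinol (benzene-1,3,5-triol) | Oc1cc(O)cc(O)c1 | starting material
2 | hexanoyl chloride | CCCCCC(=O)Cl | starting material
3 | 1-(2,4,6-trihydroxyphenyl)hexan-1-one (hexanoylphloroglucinol) | CCCCCC(=O)c1c(O)cc(O)cc1O | intermediate
4 | (E)-4-methylpent-2-enal | CC(C)/C=C/C=O | starting material
5 | (5aR,10bS)-2-mesityl-1-[(E)-4-methylpent-2-enoyl]-5a,10b-dihydro-4H,6H-indeno[2,1-b][1,2,4]triazolo[4,3-d][1,4]oxazin-2-ium, catalyst-bound cation, not isolated | CC(C)/C=C/C(=O)c1n2[C@H]3c4ccccc4C[C@H]3OCc2n[n+]1-c1c(C)cc(C)cc1C | intermediate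
6 | (4R)-6-hexanoyl-5,7-dihydroxy-4-isopropylchroman-2-one (lactone ring A closed on the phenol para to the ketone) | CCCCCC(=O)c1c(O)c2[C@@H](C(C)C)CC(=O)Oc2cc1O | intermediate
7 | (E)-5-methylhex-2-enal | CC(C)C/C=C/C=O | starting material
8 | (5aR,10bS)-2-mesityl-1-[(E)-5-methylhex-2-enoyl]-5a,10b-dihydro-4H,6H-indeno[2,1-b][1,2,4]triazolo[4,3-d][1,4]oxazin-2-ium, catalyst-bound cation, not isolated | CC(C)C/C=C/C(=O)c1n2[C@H]3c4ccccc4C[C@H]3OCc2n[n+]1-c1c(C)cc(C)cc1C | intermediate
9 | (4R,10S)-6-hexanoyl-5-hydroxy-10-isobutyl-4-isopropyl-3,4,9,10-tetrahydro-2H,8H-pyrano[2,3-f]chromene-2,8-dione | CCCCCC(=O)c1c(O)c2[C@@H](C(C)C)CC(=O)Oc2c2[C@@H](CC(C)C)CC(=O)Oc12 | intermediate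
10 | 2,2,4,4-tetramethylcyclobutane-1,3-dione (dimethylketene dimer) | CC1(C)C(=O)C(C)(C)C1=O | starting material
11 | 3,9-bis(2,2,4-trimethyl-3-oxopentanoyl) derivative of 9, present as lithium enolates and drawn neutral, not isolated; alkyl-bearing carbons spatially unchanged (now labelled 4S,10S by priority), C-3 and C-9 enolised | CCCCCC(=O)c1c(O)c2[C@@H](C(C)C)C(C(=O)C(C)(C)C(=O)C(C)C)C(=O)Oc2c2[C@@H](CC(C)C)C(C(=O)C(C)(C)C(=O)C(C)C)C(=O)Oc12 | intermediate
12 | hexanoylphloroglucinol bearing (R)-CH(isobutyl)(syncarpyl) and (R)-CH(isopropyl)(syncarpyl) on the two remaining ring carbons, syncarpyl = 2-hydroxy-3,3,5,5-tetramethyl-4,6-dioxocyclohex-1-enyl | CCCCCC(=O)c1c(O)c([C@@H](CC(C)C)C2=C(O)C(C)(C)C(=O)C(C)(C)C2=O)c(O)c([C@H](C2=C(O)C(C)(C)C(=O)C(C)(C)C2=O)C(C)C)c1O | target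

**Totals**
Total step count: 4. Longest linear sequence: 4 (1 → 3 → 6 → 9 → 12).

**Steps most likely to fail**

Step 4.
- Risks: a hindered enolate must add to a hindered ketone. Proton shuffling can park the material as the β-keto-lactone enolate. O-acylation competes with C-acylation. Stray enolisation of the hexanoyl chain next to lactone ring B could start a Baker–Venkataraman-type acyl shift.
- Fallback, from 9 and 10 back to 12: the order of the two C–C bond formations is reversed and the work is split in two. Compound 10 is opened with MeOH and catalytic NaOMe (retro-Claisen) to methyl 2,2,4-trimethyl-3-oxopentanoate F1. Its tertiary lithium enolate (LiN(iPr)2, THF, −78 → −20 °C, 5 equiv) is acylated by the two aryl-lactone carbonyls of 9 in a crossed Claisen reaction, with the ring phenoxides as internal leaving groups. This gives the ring-opened bis(triketo ester) F2, isolated after a cold quench. KOtBu in THF at 0 °C then closes both carbocycles together by a double Dieckmann condensation of the two CH2 groups onto the methyl esters, the way syncarpic acid itself is made. This closure gives the stabilised enolates directly, and acidification gives 12.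

Step 3.
- Risk: 6 carries one acylated oxygen and a ketone, so it is a much weaker carbon nucleophile than 3. It may only be O-acylated or may react too slowly.
- Fallback, from 6 back to 9: 6 is esterified at the less hindered 7-OH with commercial (E)-5-methylhex-2-enoic acid (N-(3-dimethylaminopropyl)-N'-ethylcarbodiimide hydrochloride, catalytic 4-dimethylaminopyridine, CH2Cl2). This gives (4R)-6-hexanoyl-5-hydroxy-4-isopropyl-2-oxochroman-7-yl (E)-5-methylhex-2-enoate F3. The same chiral triazolium salt (20 mol%, iPr2NEt, toluene, 40 °C, no oxidant) cleaves this activated aryl ester to a tight ion pair of 8 and the phenoxide. The pair recombines first C–C and then O–C, a carbene-catalysed enol-ester to dihydropyranone rearrangement type, and gives 9. The phenoxide is then present in full amount next to the electrophile.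

Step 2.
- Risks: the enantiomeric excess may be moderate with the β-branched enal, some double annulation may occur, and the oxidant meets a free triphenol. Lactone closure on an ortho phenol instead of the para phenol would be harmless, since every lactone C–O bond is cleaved in step 4 and all such isomers end as 12.
- Fallback, from 3 and 4 back to 6: iminium catalysis replaces carbene catalysis. With (2R,5R)-5-benzyl-2-tert-butyl-3-methylimidazolidin-4-one·CF3CO2H (20 mol%, CH2Cl2–iPrOH, −40 °C), 3 adds to 4 in an enantioselective Friedel–Crafts conjugate addition. The sense of induction is known from the (2S,5S) catalyst, which gives the opposite series with enals and electron-rich arenes. The aldehyde closes on the phenol to the lactol (4R)-1-(2,5,7-trihydroxy-4-isopropylchroman-6-yl)hexan-1-one F4. Oxidation of the lactol with Ag2CO3 on Celite (toluene, 80 °C) gives 6.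

**Further compounds**
F1 | step 4 | methyl 2,2,4-trimethyl-3-oxopentanoate | COC(=O)C(C)(C)C(=O)C(C)C
F2 | step 4 | ring-opened bis(triketo ester): hexanoylphloroglucinol bearing (S)-CH(isobutyl)CH2COCMe2COCMe2CO2Me and (R)-CH(isopropyl)CH2COCMe2COCMe2CO2Me on the two remaining ring carbons | CCCCCC(=O)c1c(O)c([C@@H](CC(C)C)CC(=O)C(C)(C)C(=O)C(C)(C)C(=O)OC)c(O)c([C@H](CC(=O)C(C)(C)C(=O)C(C)(C)C(=O)OC)C(C)C)c1O
F3 | step 3 | (4R)-6-hexanoyl-5-hydroxy-4-isopropyl-2-oxochroman-7-yl (E)-5-methylhex-2-enoate | CCCCCC(=O)c1c(O)c2[C@@H](C(C)C)CC(=O)Oc2cc1OC(=O)/C=C/CC(C)C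
F4 | step 2 | (4R)-1-(2,5,7-trihydroxy-4-isopropylchroman-6-yl)hexan-1-one (lactol, anomeric mixture) | CCCCCC(=O)c1c(O)c2[C@@H](C(C)C)CC(O)Oc2cc1O
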